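**Retrosynthetic overview**
1. Last step: one i-Bu2AlH reduction turns the Z nitrile diester 27 into the enal and both primary alcohols; the nitrile comes from an HWE reaction on the ring B ketone and the tertiary carbinol from methyl addition to the other ketone.
2. Union: the disubstituted C=C of the (E,E)-diene is made by Julia–Kocienski olefination of ring A sulfone 10 with ring B enal 22.
3. Ring A (closed in step 3): enantioselective Brønsted-acid (IDPi) protonative cyclization of the achiral keto ester 4, then methylenation, reduction and sulfone formation.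
4. Ring B (closed in step 8): thiourea-catalysed Michael addition of keto ester 14 to nitroalkene 13, then intramolecular nitro-Michael addition; nitro is converted to a ketal, and the quaternary carbon is set by Michael addition to acrolein.
5. Order: ring A and ring B are each closed before the fragments are joined in step 12; no ring is formed after the union.

Assumption: the catalyst antipode chosen for step 3 is the one taken to give the drawn configuration; if the facial sense proves opposite, the mirror-image catalyst is used. For step 8, the enantiomer of the thiourea is fixed in a first screen.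
Abbreviation: Dn = (3E,5E)-4-methyl-6-[(1R,3S)-2,2,3-trimethyl-6-methylidenecyclohexyl]hexa-3,5-dien-1-yl.

**Fragment A (ring A sulfone)**

Step 1
Reactants: 1 2,3-dimethylbuta-1,3-diene
Product: 2 1-bromo-2,3-dimethylbut-2-ene
Conditions: HBr (48% aq.), −10 °C → rt
Reagents that add atoms: hydrogen bromide, Br
Why: Electrophilic 1,4-hydrobromination of the diene under thermodynamic control gives the primary allylic bromide with the tetrasubstituted alkene.

Step 2
Reactants: 2 1-bromo-2,3-dimethylbut-2-ene; 3 methyl acetoacetate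
Product: 4 methyl 6,7-dimethyl-3-oxooct-6-enoate
Conditions: NaH then n-BuLi, THF, 0 °C; then 2, 0 °C → rt
Reagents that add atoms: none
Why: Weiler dianion alkylation, in which the terminal carbanion of the acetoacetate dianion displaces the allylic bromide (SN2) and places the alkene four atoms from the nucleophilic C2.

Step 3
Reactants: 4 methyl 6,7-dimethyl-3-oxooct-6-enoate
Product: 5 methyl (1S,3S)-2,2,3-trimethyl-6-oxocyclohexane-1-carboxylate
Conditions: chiral IDPi Brønsted acid (imidodiphosphorimidate on 3,3′-diaryl-BINOL backbones, N-triflyl; 3 mol%), (CF3)3COH/CHCl3, −40 °C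
Reagents that add atoms: none
Why: Proposed new method: the confined chiral acid protonates one face of the tetrasubstituted alkene at C6 while the enol carbon C2 of the β-keto ester closes the six-membered ring on the developing tertiary cation at C7 through a chair transition state, which sets the methyl-bearing carbon as 3S, whereas C1 is epimerisable and settles cis (diequatorial, 1S); the closest known reactions are IDPi-catalysed proton-initiated polyene cyclizations of trisubstituted alkenes with oxygen terminators and the racemic SnCl4-mediated β-keto ester–olefin cyclization, neither shown for a tetrasubstituted initiating alkene with a carbon-acid terminator.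

Step 4
Reactants: 5 methyl (1S,3S)-2,2,3-trimethyl-6-oxocyclohexane-1-carboxylate
Product: 6 methyl (1R,3S)-2,2,3-trimethyl-6-methylidenecyclohexane-1-carboxylate
Conditions: Ph3PCH3Br, KOt-Bu, THF, 0 °C → rt
Reagents that add atoms: methyltriphenylphosphonium bromide, C[P+](c1ccccc1)(c1ccccc1)c1ccccc1.[Br-]
Why: Wittig methylenation, which works on β-keto esters of this kind because the α-proton next to the quaternary carbon is slow to enolise, so the cis ester stereocentre is carried over.

Step 5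
Reactants: 6 methyl (1R,3S)-2,2,3-trimethyl-6-methylidenecyclohexane-1-carboxylate
Product: 7 [(1R,3S)-2,2,3-trimethyl-6-methylidenecyclohexyl]methanol
Conditions: LiAlH4, Et2O, 0 °C
Reagents that add atoms: none
Why: Hydride reduction of the ester to the primary alcohol, with no stereocentre touched.

Step 6
Reactants: 7 [(1R,3S)-2,2,3-trimethyl-6-methylidenecyclohexyl]methanol; 8 1-phenyl-1H-tetrazole-5-thiol
Product: 10 1-phenyl-5-({[(1R,3S)-2,2,3-trimethyl-6-methylidenecyclohexyl]methyl}sulfonyl)-1H-tetrazole, via sulfide 9 (not isolated)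
Conditions: PPh3, DIAD, THF, 0 °C → rt; then (NH4)6Mo7O24·4H2O (cat.), 30% H2O2, EtOH, rt
Reagents that add atoms: hydrogen peroxide, OO
Why: Mitsunobu thioetherification (SN2 at the primary carbon) followed by molybdate-catalysed sulfide-to-sulfone oxidation, which leaves the hindered 1,1-disubstituted alkene intact.

**Fragment B (ring B enal)**

Step 7
Reactants: 11 methyl 4-oxobutanoate; 12 nitromethane
Product: 13 methyl (4E)-5-nitropent-4-enoate
Conditions: piperidine (10 mol%), 4 Å MS, toluene, reflux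
Reagents that add atoms: none
Why: Amine-catalysed Henry condensation–dehydration through the iminium gives the E nitroalkene without a free γ-hydroxy ester that could lactonise.

Step 8
Reactants: 13 methyl (4E)-5-nitropent-4-enoate; 14 methyl 5-methoxy-3-oxopentanoate
Product: 17 methyl (5S,6S)-2-hydroxy-6-(3-methoxy-3-oxopropyl)-5-nitrocyclohex-1-ene-1-carboxylate, via Michael adduct 15 (not isolated), via vinyl ketone 16 (not isolated)
Conditions: 1-[3,5-bis(trifluoromethyl)phenyl]-3-[trans-2-(dimethylamino)cyclohexyl]thiourea (10 mol%, the enantiomer that delivers 3S in 15), toluene, −20 °C; then DBU, MeCN, 40 °C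
Reagents that add atoms: none
Why: Bifunctional thiourea–amine catalysed Michael addition of the β-keto ester to the nitroalkene sets the side-chain-bearing carbon (3S in 15, C6 in 17) by hydrogen-bond-directed attack on one alkene face, after which DBU eliminates methanol (E1cB) and the nitronate closes ring B by intramolecular Michael addition to give the equilibrated trans nitro isomer.

Step 9
Reactants: 17 methyl (5S,6S)-2-hydroxy-6-(3-methoxy-3-oxopropyl)-5-nitrocyclohex-1-ene-1-carboxylate
Product: 18 methyl (6S)-2-hydroxy-5,5-dimethoxy-6-(3-methoxy-3-oxopropyl)cyclohex-1-ene-1-carboxylate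
Conditions: NaOMe, MeOH, 0 °C; then added to H2SO4/MeOH, −40 → 0 °C
Reagents that add atoms: methanol, CO
Why: Nef reaction run in cold acidic methanol converts the nitronate carbon into the dimethyl ketal (masked ketone), returns the β-keto ester unchanged and does not epimerise C6 at this temperature.

Step 10
Reactants: 18 methyl (6S)-2-hydroxy-5,5-dimethoxy-6-(3-methoxy-3-oxopropyl)cyclohex-1-ene-1-carboxylate; 19 acrolein
Product: 20 methyl (1R,2S)-3,3-dimethoxy-2-(3-methoxy-3-oxopropyl)-6-oxo-1-(3-oxopropyl)cyclohexane-1-carboxylate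
Conditions: Et3N (20 mol%), CH2Cl2, −20 °C → rt
Reagents that add atoms: none
Why: Base-catalysed Michael addition of the β-keto ester to acrolein, in which the enolate is attacked anti to the pseudoaxial C2 side chain (allylic strain), sets the quaternary carbon as 1R with the new chain trans to the propanoate arm.

Step 11
Reactants: 20 methyl (1R,2S)-3,3-dimethoxy-2-(3-methoxy-3-oxopropyl)-6-oxo-1-(3-oxopropyl)cyclohexane-1-carboxylate; 21 2-(triphenylphosphoranylidene)propanal
Product: 22 methyl (1R,2S)-3,3-dimethoxy-2-(3-methoxy-3-oxopropyl)-1-[(3E)-4-methyl-5-oxopent-3-en-1-yl]-6-oxocyclohexane-1-carboxylate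
Conditions: toluene, 80 °C
Reagents that add atoms: none
Why: Wittig olefination with a stabilised ylide is selective for the aldehyde over the hindered ketone and gives the E trisubstituted enal.

**Union and completion**

Step 12
Reactants: 10 1-phenyl-5-({[(1R,3S)-2,2,3-trimethyl-6-methylidenecyclohexyl]methyl}sulfonyl)-1H-tetrazole; 22 methyl (1R,2S)-3,3-dimethoxy-2-(3-methoxy-3-oxopropyl)-1-[(3E)-4-methyl-5-oxopent-3-en-1-yl]-6-oxocyclohexane-1-carboxylate
Product: 23 methyl (1R,2S)-1-Dn-3,3-dimethoxy-2-(3-methoxy-3-oxopropyl)-6-oxocyclohexane-1-carboxylate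
Conditions: 10, KN(SiMe3)2, DME, −78 °C; then 22, −78 °C → rt
Reagents that add atoms: none
Why: Julia–Kocienski olefination, in which the pre-metalated tetrazolyl sulfone adds to the aldehyde faster than to the hindered ketone or the esters and Smiles rearrangement–elimination gives the E disubstituted alkene that completes the (E,E)-diene.

Step 13
Reactants: 23 methyl (1R,2S)-1-Dn-3,3-dimethoxy-2-(3-methoxy-3-oxopropyl)-6-oxocyclohexane-1-carboxylate
Product: 24 methyl (1R,2S,6S)-1-Dn-6-hydroxy-3,3-dimethoxy-2-(3-methoxy-3-oxopropyl)-6-methylcyclohexane-1-carboxylate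
Conditions: MeMgBr, CeCl3, THF, −78 °C
Reagents that add atoms: methylmagnesium bromide, C[Mg]Br
Why: Cerium-assisted Grignard addition is selective for the ketone over the esters, and attack anti to the ester on the neighbouring quaternary carbon (polar Felkin–Anh; the ester is axial in the favoured chair) sets C6 as S with the hydroxyl cis to the ester.

Step 14
Reactants: 24 methyl (1R,2S,6S)-1-Dn-6-hydroxy-3,3-dimethoxy-2-(3-methoxy-3-oxopropyl)-6-methylcyclohexane-1-carboxylate
Product: 25 methyl (1R,2S,6S)-1-Dn-6-hydroxy-2-(3-methoxy-3-oxopropyl)-6-methyl-3-oxocyclohexane-1-carboxylate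
Conditions: PPTS, acetone/H2O, rt
Reagents that add atoms: water, O
Why: Mild acid hydrolysis of the labile dimethyl ketal frees the C3 ketone without dehydrating the tertiary alcohol or isomerising the exocyclic alkene.

Step 15
Reactants: 25 methyl (1R,2S,6S)-1-Dn-6-hydroxy-2-(3-methoxy-3-oxopropyl)-6-methyl-3-oxocyclohexane-1-carboxylate; 26 diethyl (1-cyanoethyl)phosphonate
Product: 27 methyl (1R,2R,3Z,6S)-3-(1-cyanoethylidene)-1-Dn-6-hydroxy-2-(3-methoxy-3-oxopropyl)-6-methylcyclohexane-1-carboxylate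
Conditions: 26, NaH, THF, 0 °C; then 25, 0 → 50 °C
Reagents that add atoms: none
Why: Horner–Wadsworth–Emmons olefination, in which the reversible oxaphosphetane places the bulky C2 side of the ring cis to the small linear nitrile and not to the methyl group, gives the Z tetrasubstituted alkene, and the weakly basic phosphonate anion neither epimerises C2 nor deprotonates the tertiary alcohol.

Step 16
Reactants: 27 methyl (1R,2R,3Z,6S)-3-(1-cyanoethylidene)-1-Dn-6-hydroxy-2-(3-methoxy-3-oxopropyl)-6-methylcyclohexane-1-carboxylate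
Product: 29 (2Z)-2-[(2R,3S,4S)-3-Dn-4-hydroxy-3-(hydroxymethyl)-2-(3-hydroxypropyl)-4-methylcyclohexylidene]propanal, via aldimine 28 (not isolated)
Conditions: i-Bu2AlH (excess), CH2Cl2/toluene, −78 → 0 °C; then aq. KNaC4H4O6 (potassium sodium tartrate), SiO2
Reagents that add atoms: water, O
Why: i-Bu2AlH reduces both esters to primary alcohols and the conjugated nitrile only as far as the N-aluminio aldimine, which is hydrolysed on work-up to the Z enal with the alkene geometry retained.

**Compound list**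
1 | 2,3-dimethylbuta-1,3-diene | C=C(C)C(C)=C | starting material
2 | 1-bromo-2,3-dimethylbut-2-ene | CC(C)=C(C)CBr | intermediate
3 | methyl acetoacetate | CC(=O)CC(=O)OC | starting material
4 | methyl 6,7-dimethyl-3-oxooct-6-enoate | COC(=O)CC(=O)CCC(C)=C(C)C | intermediate
5 | methyl (1S,3S)-2,2,3-trimethyl-6-oxocyclohexane-1-carboxylate (cis) | O=C1CC[C@H](C)C(C)(C)[C@@H]1C(=O)OC | intermediate
6 | methyl (1R,3S)-2,2,3-trimethyl-6-methylidenecyclohexane-1-carboxylate | C=C1CC[C@H](C)C(C)(C)[C@@H]1C(=O)OC | intermediate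
7 | [(1R,3S)-2,2,3-trimethyl-6-methylidenecyclohexyl]methanol | C=C1CC[C@H](C)C(C)(C)[C@@H]1CO | intermediate
8 | 1-phenyl-1H-tetrazole-5-thiol | SC1=NN=NN1c1ccccc1 | starting material
9 | 1-phenyl-5-({[(1R,3S)-2,2,3-trimethyl-6-methylidenecyclohexyl]methyl}sulfanyl)-1H-tetrazole | C=C1CC[C@H](C)C(C)(C)[C@@H]1CSC1=NN=NN1c1ccccc1 | intermediate
10 | 1-phenyl-5-({[(1R,3S)-2,2,3-trimethyl-6-methylidenecyclohexyl]methyl}sulfonyl)-1H-tetrazole | C=C1CC[C@H](C)C(C)(C)[C@@H]1CS(=O)(=O)C1=NN=NN1c1ccccc1 | intermediate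
11 | methyl 4-oxobutanoate | COC(=O)CCC=O | starting material
12 | nitromethane | C[N+](=O)[O-] | starting material
13 | methyl (4E)-5-nitropent-4-enoate | COC(=O)CC/C=C/[N+](=O)[O-] | intermediate
14 | methyl 5-methoxy-3-oxopentanoate | COCCC(=O)CC(=O)OC | starting material
15 | dimethyl (3S)-2-(3-methoxypropanoyl)-3-(nitromethyl)hexanedioate (C2 epimers) | COC(=O)C(C(=O)CCOC)[C@@H](C[N+](=O)[O-])CCC(=O)OC | intermediate
16 | dimethyl (3S)-3-(nitromethyl)-2-(prop-2-enoyl)hexanedioate (C2 epimers) | COC(=O)C(C(=O)C=C)[C@@H](C[N+](=O)[O-])CCC(=O)OC | intermediate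
17 | methyl (5S,6S)-2-hydroxy-6-(3-methoxy-3-oxopropyl)-5-nitrocyclohex-1-ene-1-carboxylate (enol tautomer of the β-keto ester) | COC(=O)C1=C(O)CC[C@H]([N+](=O)[O-])[C@H]1CCC(=O)OC | intermediate
18 | methyl (6S)-2-hydroxy-5,5-dimethoxy-6-(3-methoxy-3-oxopropyl)cyclohex-1-ene-1-carboxylate (enol tautomer of the β-keto ester) | COC(=O)C1=C(O)CCC(OC)(OC)[C@H]1CCC(=O)OC | intermediate
19 | acrolein | C=CC=O | starting material
20 | methyl (1R,2S)-3,3-dimethoxy-2-(3-methoxy-3-oxopropyl)-6-oxo-1-(3-oxopropyl)cyclohexane-1-carboxylate | O=CCC[C@@]1(C(=O)OC)[C@H](CCC(=O)OC)C(OC)(OC)CCC1=O | intermediate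
21 | 2-(triphenylphosphoranylidene)propanal | CC(C=O)=P(c1ccccc1)(c1ccccc1)c1ccccc1 | starting material
22 | methyl (1R,2S)-3,3-dimethoxy-2-(3-methoxy-3-oxopropyl)-1-[(3E)-4-methyl-5-oxopent-3-en-1-yl]-6-oxocyclohexane-1-carboxylate | O=C/C(C)=C/CC[C@@]1(C(=O)OC)[C@H](CCC(=O)OC)C(OC)(OC)CCC1=O | intermediate
23 | methyl (1R,2S)-1-Dn-3,3-dimethoxy-2-(3-methoxy-3-oxopropyl)-6-oxocyclohexane-1-carboxylate | C=C1CC[C@H](C)C(C)(C)[C@@H]1/C=C/C(C)=C/CC[C@@]1(C(=O)OC)[C@H](CCC(=O)OC)C(OC)(OC)CCC1=O | intermediate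
24 | methyl (1R,2S,6S)-1-Dn-6-hydroxy-3,3-dimethoxy-2-(3-methoxy-3-oxopropyl)-6-methylcyclohexane-1-carboxylate | C=C1CC[C@H](C)C(C)(C)[C@@H]1/C=C/C(C)=C/CC[C@@]1(C(=O)OC)[C@H](CCC(=O)OC)C(OC)(OC)CC[C@]1(C)O | intermediate
25 | methyl (1R,2S,6S)-1-Dn-6-hydroxy-2-(3-methoxy-3-oxopropyl)-6-methyl-3-oxocyclohexane-1-carboxylate | C=C1CC[C@H](C)C(C)(C)[C@@H]1/C=C/C(C)=C/CC[C@@]1(C(=O)OC)[C@H](CCC(=O)OC)C(=O)CC[C@]1(C)O | intermediate
26 | diethyl (1-cyanoethyl)phosphonate | CCOP(=O)(OCC)C(C)C#N | starting material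
27 | methyl (1R,2R,3Z,6S)-3-(1-cyanoethylidene)-1-Dn-6-hydroxy-2-(3-methoxy-3-oxopropyl)-6-methylcyclohexane-1-carboxylate | C=C1CC[C@H](C)C(C)(C)[C@@H]1/C=C/C(C)=C/CC[C@@]1(C(=O)OC)[C@H](CCC(=O)OC)/C(=C(/C)C#N)CC[C@]1(C)O | intermediate
28 | (2Z)-2-[(2R,3S,4S)-3-Dn-4-hydroxy-3-(hydroxymethyl)-2-(3-hydroxypropyl)-4-methylcyclohexylidene]propan-1-imine | C=C1CC[C@H](C)C(C)(C)[C@@H]1/C=C/C(C)=C/CC[C@@]1(CO)[C@H](CCCO)/C(=C(/C)C=N)CC[C@]1(C)O | intermediate
29 | (2Z)-2-[(2R,3S,4S)-3-Dn-4-hydroxy-3-(hydroxymethyl)-2-(3-hydroxypropyl)-4-methylcyclohexylidene]propanal (CNP0149035.1) | C=C1CC[C@H](C)C(C)(C)[C@@H]1/C=C/C(C)=C/CC[C@@]1(CO)[C@H](CCCO)/C(=C(/C)C=O)CC[C@]1(C)O | target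

**Totals**
Total step count: 16.
Longest linear sequence: 11 steps (1–6, then 12–16).

**The three steps most likely to fail**

Step 3 (the proposed new method). The acid may only isomerise the alkene, the enol oxygen may close instead of carbon, or the ee may be low. The fallback sets out from 4 and comes back at 7. SnCl4 in CH2Cl2 at 0 °C effects the known racemic β-keto ester–olefin cyclization of 4 to rac-methyl (1S,3S)-2,2,3-trimethyl-6-oxocyclohexane-1-carboxylate F1. Wittig methylenation as in step 4 gives rac-methyl (1R,3S)-2,2,3-trimethyl-6-methylidenecyclohexane-1-carboxylate F2, and LiAlH4 gives rac-[(1R,3S)-2,2,3-trimethyl-6-methylidenecyclohexyl]methanol F3. Lipase PS with vinyl acetate in t-BuOMe then acetylates the unwanted enantiomer to [(1S,3R)-2,2,3-trimethyl-6-methylidenecyclohexyl]methyl acetate F4; the unreacted alcohol is 7, with ee raised by running past 50% conversion.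

Step 13. The facial selectivity of methyl addition is predicted, not precedented, and the unhindered side-chain ester may compete. The fallback sets out from 23 and comes back at 29. Corey–Chaykovsky methylene transfer (Me3S+ I−, KN(SiMe3)2, THF) gives the spiro-epoxide methyl (3S,4R,5S)-4-Dn-6,6-dimethoxy-5-(3-methoxy-3-oxopropyl)-1-oxaspiro[2.5]octane-4-carboxylate F5; the sulfoxonium ylide would give the other face if that is what is needed. LiAlH4 opens the epoxide at CH2 and reduces both esters to (1S,2S,3S)-2-Dn-2-(hydroxymethyl)-3-(3-hydroxypropyl)-4,4-dimethoxy-1-methylcyclohexan-1-ol F6. PPTS in wet acetone gives (2S,3S,4S)-3-Dn-4-hydroxy-3-(hydroxymethyl)-2-(3-hydroxypropyl)-4-methylcyclohexan-1-one F7. HWE reaction with 26 gives (2Z)-2-[(2R,3S,4S)-3-Dn-4-hydroxy-3-(hydroxymethyl)-2-(3-hydroxypropyl)-4-methylcyclohexylidene]propanenitrile F8, and i-Bu2AlH then gives 29 through 28.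

Step 15. Addition to the hindered ketone may be slow and the Z selectivity incomplete. The fallback sets out from 25 and comes back at 29. Isopropenylmagnesium bromide with CeCl3 adds to the ketone to give methyl (1R,2S,6S)-1-Dn-3,6-dihydroxy-2-(3-methoxy-3-oxopropyl)-6-methyl-3-(prop-1-en-2-yl)cyclohexane-1-carboxylate F9 (C3 epimers). Pyridinium chlorochromate (C5H5NH[CrO3Cl]) effects the Babler–Dauben oxidative 1,3-transposition to methyl (1R,2R,3Z,6S)-1-Dn-6-hydroxy-2-(3-methoxy-3-oxopropyl)-6-methyl-3-(1-oxopropan-2-ylidene)cyclohexane-1-carboxylate F10; this route does not control the alkene geometry, so the Z isomer is separated by chromatography. i-Bu2AlH reduces the enal and both esters to (2Z)-2-[(2R,3S,4S)-3-Dn-4-hydroxy-3-(hydroxymethyl)-2-(3-hydroxypropyl)-4-methylcyclohexylidene]propan-1-ol F11, and MnO2 oxidises only the allylic primary alcohol to 29.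

**Further compounds**
F1 | step 3 | rac-methyl (1S,3S)-2,2,3-trimethyl-6-oxocyclohexane-1-carboxylate (racemate, one enantiomer drawn) | O=C1CC[C@H](C)C(C)(C)[C@@H]1C(=O)OC
F2 | step 3 | rac-methyl (1R,3S)-2,2,3-trimethyl-6-methylidenecyclohexane-1-carboxylate (racemate, one enantiomer drawn) | C=C1CC[C@H](C)C(C)(C)[C@@H]1C(=O)OC
F3 | step 3 | rac-[(1R,3S)-2,2,3-trimethyl-6-methylidenecyclohexyl]methanol (racemate, one enantiomer drawn) | C=C1CC[C@H](C)C(C)(C)[C@@H]1CO
F4 | step 3 | [(1S,3R)-2,2,3-trimethyl-6-methylidenecyclohexyl]methyl acetate | C=C1CC[C@@H](C)C(C)(C)[C@H]1COC(C)=O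
F5 | step 13 | methyl (3S,4R,5S)-4-Dn-6,6-dimethoxy-5-(3-methoxy-3-oxopropyl)-1-oxaspiro[2.5]octane-4-carboxylate | C=C1CC[C@H](C)C(C)(C)[C@@H]1/C=C/C(C)=C/CC[C@@]1(C(=O)OC)[C@H](CCC(=O)OC)C(OC)(OC)CC[C@@]12CO2
F6 | step 13 | (1S,2S,3S)-2-Dn-2-(hydroxymethyl)-3-(3-hydroxypropyl)-4,4-dimethoxy-1-methylcyclohexan-1-ol | C=C1CC[C@H](C)C(C)(C)[C@@H]1/C=C/C(C)=C/CC[C@@]1(CO)[C@H](CCCO)C(OC)(OC)CC[C@]1(C)O
F7 | step 13 | (2S,3S,4S)-3-Dn-4-hydroxy-3-(hydroxymethyl)-2-(3-hydroxypropyl)-4-methylcyclohexan-1-one | C=C1CC[C@H](C)C(C)(C)[C@@H]1/C=C/C(C)=C/CC[C@@]1(CO)[C@H](CCCO)C(=O)CC[C@]1(C)O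
F8 | step 13 | (2Z)-2-[(2R,3S,4S)-3-Dn-4-hydroxy-3-(hydroxymethyl)-2-(3-hydroxypropyl)-4-methylcyclohexylidene]propanenitrile | C=C1CC[C@H](C)C(C)(C)[C@@H]1/C=C/C(C)=C/CC[C@@]1(CO)[C@H](CCCO)/C(=C(/C)C#N)CC[C@]1(C)O
F9 | step 15 | methyl (1R,2S,6S)-1-Dn-3,6-dihydroxy-2-(3-methoxy-3-oxopropyl)-6-methyl-3-(prop-1-en-2-yl)cyclohexane-1-carboxylate (C3 epimers) | C=C1CC[C@H](C)C(C)(C)[C@@H]1/C=C/C(C)=C/CC[C@@]1(C(=O)OC)[C@H](CCC(=O)OC)C(O)(C(C)=C)CC[C@]1(C)O
F10 | step 15 | methyl (1R,2R,3Z,6S)-1-Dn-6-hydroxy-2-(3-methoxy-3-oxopropyl)-6-methyl-3-(1-oxopropan-2-ylidene)cyclohexane-1-carboxylate | C=C1CC[C@H](C)C(C)(C)[C@@H]1/C=C/C(C)=C/CC[C@@]1(C(=O)OC)[C@H](CCC(=O)OC)/C(=C(/C)C=O)CC[C@]1(C)O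
F11 | step 15 | (2Z)-2-[(2R,3S,4S)-3-Dn-4-hydroxy-3-(hydroxymethyl)-2-(3-hydroxypropyl)-4-methylcyclohexylidene]propan-1-ol | C=C1CC[C@H](C)C(C)(C)[C@@H]1/C=C/C(C)=C/CC[C@@]1(CO)[C@H](CCCO)/C(=C(/C)CO)CC[C@]1(C)O
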